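Retrosynthesis first cuts the acyl–O bond at C1. It then cuts C8–C9 and C5–C10 together while restoring C1–C5, and finally C1–C10, C8–C12, C5–C6 and one C4–CH3 bond.
The enabling feature is in ring A: the oxygen-bearing C1 is bonded to the quaternary C10, which is an α-quaternary ketone (a pinacol retron). The migrating atom C5 is shared by rings A and B.
In the forward direction the five-membered ring C1–C5 is made first and receives a C10=C9 alkenyl group and a C6–C7–C8≡C12 chain. One cascade then closes ring B through a transient seven-membered ring and expands the five-membered ring to ring A.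
The endgame is C1 reduction, esterification, transposition of the 8(12)-alkene to the 7-ene-12-ol, double oxidation and phenol release.
C5 comes from an asymmetric decarboxylative allylation. The C1 carbinol comes from epoxidation anti to the C5 chain, which places the alkenyl group cis to C6 as a trans-decalin requires. C10 and C9 are set in the cascade (retention at C5, (E)-alkene geometry), and C1-OH by hydride attack anti to the C10 methyl group.

Key step: step 13

Numbering remark: drimane numbering is used for all intermediates. Ring A is C1, C2, C3, C4, C5, C10; ring B is C5 to C10; C11 sits on C9 and C12 on C8.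
Assumption: the (R,R) ligand in step 2 is taken to give (S)-4; if the sense of induction is opposite, the (S,S) ligand is used.

Step 1
Reactants: 1 3-methylcyclopent-2-en-1-one
Product: 3 allyl 3,3-dimethylcyclopent-1-en-1-yl carbonate, via magnesium enolate 2 (not isolated)
Conditions: MeMgBr, CuBr·SMe2 (10 mol %), THF, −30 °C; then DMPU, allyl chloroformate, −78 to 0 °C
Reagents that add atoms: methylmagnesium bromide, C[Mg]Br; allyl chloroformate, C=CCOC(=O)Cl
Why: Copper-catalysed conjugate addition builds the C4 gem-dimethyl carbon and releases the enolate only toward C5, and O-acylation in the presence of DMPU stores this regiochemistry as the allyl enol carbonate (conjugate addition/enolate trapping).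

Step 2
Reactants: 3 allyl 3,3-dimethylcyclopent-1-en-1-yl carbonate
Product: 4 (S)-2-allyl-3,3-dimethylcyclopentan-1-one
Conditions: Pd2(dba)3·CHCl3 (2.5 mol %), (R,R)-ANDEN-phenyl Trost ligand (5.5 mol %), toluene, 23 °C
Reagents that add atoms: none
Why: In this decarboxylative asymmetric allylic alkylation, zerovalent palladium ionises the carbonate, CO2 is lost and the chiral allylpalladium enolate pair recombines at C5 under neutral conditions that should not racemise the tertiary centre, so the ligand sets C5.

Step 3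
Reactants: 4 (S)-2-allyl-3,3-dimethylcyclopentan-1-one
Product: 6 (S)-5-allyl-4,4-dimethylcyclopent-1-en-1-yl trifluoromethanesulfonate, via lithium enolate 5 (not isolated)
Conditions: LDA, THF, −78 °C; then PhNTf2, −78 to 0 °C
Reagents that add atoms: N-phenylbis(trifluoromethanesulfonimide), O=S(=O)(N(c1ccccc1)S(=O)(=O)C(F)(F)F)C(F)(F)F
Why: Kinetic deprotonation takes the open C2-H rather than the C5-H next to the quaternary C4, so enolate triflation should give the C1=C2 enol triflate with C5 untouched.

Step 4
Reactants: 7 but-2-yn-1-ol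
Product: 8 tert-butyl(but-2-yn-1-yloxy)dimethylsilane
Conditions: TBSCl, imidazole, CH2Cl2, 0 °C to rt
Reagents that add atoms: tert-butyldimethylsilyl chloride, CC(C)(C)[Si](C)(C)Cl
Why: Standard silylation of a primary alcohol protects the future C11 oxygen through all steps up to step 18.

Step 5
Reactants: 8 tert-butyl(but-2-yn-1-yloxy)dimethylsilane
Product: 9 (Z)-tert-butyldimethyl{[3-(4,4,5,5-tetramethyl-1,3,2-dioxaborolan-2-yl)but-2-en-1-yl]oxy}silane (methyl cis to CH2O)
Conditions: B2pin2, CuCl (5 mol %), PCy3 (6 mol %), NaOt-Bu (10 mol %), MeOH (2 equiv), toluene, rt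
Reagents that add atoms: bis(pinacolato)diboron, CC1(C)OB(OC1(C)C)B1OC(C)(C)C(C)(C)O1
Why: Copper-catalysed syn-protoboration of an internal propargylic ether places boron on the carbon remote from the CH2O group, so the methyl and CH2OTBS groups end cis on the alkene.

Step 6
Reactants: 6 (S)-5-allyl-4,4-dimethylcyclopent-1-en-1-yl trifluoromethanesulfonate; 9 the (Z)-alkenyl boronate
Product: 10 tert-butyl{[(E)-3-((S)-5-allyl-4,4-dimethylcyclopent-1-en-1-yl)but-2-en-1-yl]oxy}dimethylsilane
Conditions: PdCl2(dppf) (5 mol %), K2CO3, dioxane/H2O, 60 °C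
Reagents that add atoms: none
Why: Suzuki–Miyaura coupling of an enol triflate with an alkenyl boronate forms the C1–C10 bond with retention of both alkene geometries.

Step 7
Reactants: 10 the triene
Product: 11 (1S,2S,5S)-2-allyl-1-[(E)-4-(tert-butyldimethylsilyloxy)but-2-en-2-yl]-3,3-dimethyl-6-oxabicyclo[3.1.0]hexane (epoxide oxygen anti to the allyl group)
Conditions: DMDO (1.0 equiv), acetone/CH2Cl2, −40 °C
Reagents that add atoms: dimethyldioxirane, CC1(C)OO1
Why: Neutral epoxidation should take the ring alkene, which has no allylic oxygen, from the face anti to the C5 allyl group, so C1–O ends trans to C6; direct addition of an alkenyl metal to 4 would give the other C1 epimer, which can only lead to a cis-decalin.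

Step 8
Reactants: 11 the vinyl epoxide
Product: 12 (1S,2S)-2-allyl-1-[(E)-4-(tert-butyldimethylsilyloxy)but-2-en-2-yl]-3,3-dimethylcyclopentan-1-ol (OH trans and alkenyl cis to the allyl group)
Conditions: LiEt3BH, THF, 0 °C to rt; then H2O
Reagents that add atoms: none
Why: The strongly nucleophilic borohydride opens the trisubstituted epoxide by SN2 attack at the less substituted C2, leaving the C1–O bond and its configuration intact.

Step 9
Reactants: 12 the tertiary allylic alcohol
Product: 13 triethylsilyl ether of 12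
Conditions: TESOTf, 2,6-lutidine, CH2Cl2, −78 to 0 °C
Reagents that add atoms: triethylsilyl trifluoromethanesulfonate, CC[Si](CC)(CC)OS(=O)(=O)C(F)(F)F
Why: Silyl triflate silylation of a hindered tertiary alcohol blocks lactol formation in step 11 and oxygen attack on the alkyne in step 13, and it supplies the silyloxy terminator of the pinacol shift.

Step 10
Reactants: 13 the TES ether
Product: 15 3-{(1S,2S)-2-[(E)-4-(tert-butyldimethylsilyloxy)but-2-en-2-yl]-5,5-dimethyl-2-(triethylsilyloxy)cyclopentyl}propan-1-ol, via B-alkyl-9-BBN adduct 14 (not isolated)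
Conditions: 9-BBN, THF, 0 °C to rt; then NaOH, H2O2, 0 °C
Reagents that add atoms: hydrogen peroxide, OO; 9-borabicyclo[3.3.1]nonane, C1CC2CCCC(C1)B2 (atoms in 14 only)
Why: Hydroboration–oxidation with 9-BBN selects the monosubstituted allyl alkene over the hindered trisubstituted one and places oxygen on the terminal carbon C8.

Step 11
Reactants: 15 the primary alcohol
Product: 16 the corresponding propanal (C8 aldehyde)
Conditions: (n-Pr4N)RuO4 (5 mol %), NMO, 4 Å MS, CH2Cl2, rt
Reagents that add atoms: none
Why: The Ley–Griffith oxidation stops at the aldehyde under neutral conditions that both silyl ethers and the alkene tolerate.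

Step 12
Reactants: 16 the aldehyde
Product: 17 {[(1S,2S)-2-(but-3-yn-1-yl)-1-[(E)-4-(tert-butyldimethylsilyloxy)but-2-en-2-yl]-3,3-dimethylcyclopentyl]oxy}triethylsilane
Conditions: dimethyl (1-diazo-2-oxopropyl)phosphonate, K2CO3, MeOH, 0 °C to rt
Reagents that add atoms: dimethyl (1-diazo-2-oxopropyl)phosphonate, COP(=O)(OC)C(=[N+]=[N-])C(C)=O
Why: The Ohira–Bestmann variant of the Seyferth–Gilbert homologation adds C12 and gives the terminal alkyne, with no epimerisable centre next to the aldehyde.

Step 13
Reactants: 17 the cyclopentyl 1,7-enyne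
Product: 18 11-(tert-butyldimethylsilyloxy)drim-8(12)-en-1-one (trans-decalin; 5α-H, 9α-H, 10β-methyl)
Conditions: (t-Bu)2(o-biphenyl)PAuCl (10 mol %), AgSbF6 (10 mol %), i-PrOH (1.5 equiv), CH2Cl2, 0 °C to rt
Reagents that add atoms: none
Why: Proposed new method: the cationic monovalent gold complex activates the terminal alkyne, C9 of the (E)-alkene attacks the internal alkyne carbon C8 and leaves a tertiary cation at C10 beside the silyloxy carbon C1, the C1–C5 bond then shifts to C10 (pinacol step) to give the C1 ketone, and i-PrOH takes up the Et3Si group and protonates the vinyl-gold carbon C12. The closest known reaction type is the pinacol-terminated 1,6-enyne cyclisation (related to the Prins–pinacol ring-enlarging cyclopentane annulation), in which a six-membered ring forms and shrinks to five; here the tether is one CH2 longer (a 1,7-enyne), which has not been shown. Ring B closes by 7-exo-dig attack (transient ring C1-C10-C9-C8-C7-C6-C5) followed by seven-to-six contraction, and ring A arises in the same 1,2-shift by five-to-six expansion. C5 migrates with retention; C10 is set because the alkenyl group and the C6 chain are cis on the cyclopentane, so a chair-like array with C9 between C6 and H5 (rather than against the C4 methyl groups) places the C10 methyl anti to H5; C9 follows from the (E)-alkene, whose CH2OTBS group is cis to the methyl group and ends equatorial (β). The step needs C5 rather than C2 to migrate, which the bicyclic cation secures because a C2 shift would give a strained bridged ketone, and it needs carbon rather than oxygen attack on the alkyne, which the TES ether secures.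

Step 14
Reactants: 18 the decalin ketone
Product: 19 11-(tert-butyldimethylsilyloxy)drim-8(12)-en-1β-ol
Conditions: NaBH4, MeOH/CH2Cl2, 0 °C to rt
Reagents that add atoms: none
Why: Hydride should attack C1 from the α face, opposite the axial C10 methyl group as in Wieland–Miescher-type 1-decalones, giving the equatorial 1β-alcohol.

Step 15
Reactants: 20 (E)-4-hydroxycinnamic acid (p-coumaric acid)
Product: 22 (E)-3-[4-(tert-butyldimethylsilyloxy)phenyl]acrylic acid, via bis-silyl derivative 21 (not isolated)
Conditions: TBSCl (2.2 equiv), imidazole, DMF, rt; then THF/H2O, AcOH (cat.)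
Reagents that add atoms: tert-butyldimethylsilyl chloride, CC(C)(C)[Si](C)(C)Cl
Why: Exhaustive silylation followed by hydrolysis of the much more labile silyl ester leaves only the phenol protected.

Step 16
Reactants: 19 the 1β-alcohol; 22 the protected coumaric acid
Product: 23 11-(tert-butyldimethylsilyloxy)drim-8(12)-en-1β-yl (E)-3-[4-(tert-butyldimethylsilyloxy)phenyl]acrylate
Conditions: DCC, DMAP (cat.), CH2Cl2, rt to 40 °C
Reagents that add atoms: none
Why: Steglich esterification acylates the only free hydroxyl group, with the acylpyridinium species small enough to reach the hindered equatorial C1-OH.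

Step 17
Reactants: 23 the ester
Product: 24 8α,12-epoxy-11-(tert-butyldimethylsilyloxy)driman-1β-yl (E)-3-[4-(tert-butyldimethylsilyloxy)phenyl]acrylate
Conditions: DMDO, acetone/CH2Cl2, 0 °C
Reagents that add atoms: dimethyldioxirane, CC1(C)OO1
Why: The exocyclic 8(12)-alkene is the only electron-rich alkene (the cinnamate alkene is deactivated) and should be attacked from the α face, away from the axial C10 methyl group.

Step 18
Reactants: 24 the spiro-epoxide
Product: 26 11,12-dihydroxydrim-7-en-1β-yl (E)-3-[4-(tert-butyldimethylsilyloxy)phenyl]acrylate, via 12-O-TMS allyl ether 25 (not isolated)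
Conditions: TMSOTf, 2,6-lutidine, toluene, −78 °C; DBU, −78 °C to rt; then CSA (cat.), MeOH, 0 °C
Reagents that add atoms: trimethylsilyl trifluoromethanesulfonate, C[Si](C)(C)OS(=O)(=O)C(F)(F)F (atoms in 25 only)
Why: Silyl triflate opening of the 1,1-disubstituted epoxide at the tertiary C8, followed by amidine-induced loss of the accessible C7-H, is the known epoxide-to-allyl silyl ether isomerisation, and acid methanolysis then cleaves the two alkyl silyl ethers but not the acid-stable aryl silyl ether.

Step 19
Reactants: 26 the 11,12-diol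
Product: 27 11,12-dioxodrim-7-en-1β-yl (E)-3-[4-(tert-butyldimethylsilyloxy)phenyl]acrylate
Conditions: (COCl)2, DMSO, CH2Cl2, −78 °C; then Et3N, −78 to −30 °C
Reagents that add atoms: none
Why: Swern oxidation is the standard way from drim-7-ene-11,12-diols to the ene-dialdehyde, and at low temperature it should neither lactonise the diol nor epimerise C9.

Step 20
Reactants: 27 the O-silyl dialdehyde
Product: 28 1β-[(E)-4-hydroxycinnamoyloxy]drim-7-ene-11,12-dial (CNP0187624.1)
Conditions: HF·pyridine, pyridine/THF, 0 °C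
Reagents that add atoms: none
Why: Buffered fluoride cleaves the aryl silyl ether under mildly acidic conditions, avoiding the base that would epimerise the C9 aldehyde.

Compound list
1 | 3-methylcyclopent-2-en-1-one | CC1=CC(=O)CC1 | starting material
2 | bromomagnesium 3,3-dimethylcyclopent-1-en-1-olate | CC1(C)C=C(O[Mg]Br)CC1 | intermediate
3 | allyl 3,3-dimethylcyclopent-1-en-1-yl carbonate | C=CCOC(=O)OC1=CC(C)(C)CC1 | intermediate
4 | (S)-2-allyl-3,3-dimethylcyclopentan-1-one | C=CC[C@@H]1C(=O)CCC1(C)C | intermediate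
5 | lithium (S)-5-allyl-4,4-dimethylcyclopent-1-en-1-olate | C=CC[C@@H]1C(O[Li])=CCC1(C)C | intermediate
6 | (S)-5-allyl-4,4-dimethylcyclopent-1-en-1-yl trifluoromethanesulfonate | C=CC[C@@H]1C(OS(=O)(=O)C(F)(F)F)=CCC1(C)C | intermediate
7 | but-2-yn-1-ol | CC#CCO | starting material
8 | tert-butyl(but-2-yn-1-yloxy)dimethylsilane | CC#CCO[Si](C)(C)C(C)(C)C | intermediate
9 | (Z)-alkenyl pinacol boronate (methyl cis to CH2OTBS) | C/C(=C\CO[Si](C)(C)C(C)(C)C)B1OC(C)(C)C(C)(C)O1 | intermediate
10 | (S,E)-triene | C=CC[C@@H]1C(=CCC1(C)C)/C(C)=C/CO[Si](C)(C)C(C)(C)C | intermediate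
11 | (1S,2S,5S)-vinyl epoxide, oxygen anti to allyl | C=CC[C@H]1C(C)(C)C[C@@H]2O[C@]12/C(C)=C/CO[Si](C)(C)C(C)(C)C | intermediate
12 | (1S,2S)-tertiary allylic alcohol, alkenyl cis to allyl | C=CC[C@H]1C(C)(C)CC[C@@]1(O)/C(C)=C/CO[Si](C)(C)C(C)(C)C | intermediate
13 | TES ether of 12 | C=CC[C@H]1C(C)(C)CC[C@@]1(O[Si](CC)(CC)CC)/C(C)=C/CO[Si](C)(C)C(C)(C)C | intermediate
14 | B-alkyl-9-BBN adduct of 13 | C1CC2CCCC(C1)B2CCC[C@H]1C(C)(C)CC[C@@]1(O[Si](CC)(CC)CC)/C(C)=C/CO[Si](C)(C)C(C)(C)C | intermediate
15 | primary alcohol (C8-OH) | OCCC[C@H]1C(C)(C)CC[C@@]1(O[Si](CC)(CC)CC)/C(C)=C/CO[Si](C)(C)C(C)(C)C | intermediate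
16 | aldehyde (C8) | O=CCC[C@H]1C(C)(C)CC[C@@]1(O[Si](CC)(CC)CC)/C(C)=C/CO[Si](C)(C)C(C)(C)C | intermediate
17 | cyclopentyl 1,7-enyne | C#CCC[C@H]1C(C)(C)CC[C@@]1(O[Si](CC)(CC)CC)/C(C)=C/CO[Si](C)(C)C(C)(C)C | intermediate
18 | 11-(tert-butyldimethylsilyloxy)drim-8(12)-en-1-one | CC1(C)CCC(=O)[C@]2(C)[C@@H](CO[Si](C)(C)C(C)(C)C)C(=C)CC[C@@H]12 | intermediate
19 | 11-(tert-butyldimethylsilyloxy)drim-8(12)-en-1β-ol | CC1(C)CC[C@@H](O)[C@]2(C)[C@@H](CO[Si](C)(C)C(C)(C)C)C(=C)CC[C@@H]12 | intermediate
20 | (E)-4-hydroxycinnamic acid | O=C(O)/C=C/c1ccc(O)cc1 | starting material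
21 | tert-butyldimethylsilyl (E)-3-[4-(tert-butyldimethylsilyloxy)phenyl]acrylate | CC(C)(C)[Si](C)(C)OC(=O)/C=C/c1ccc(O[Si](C)(C)C(C)(C)C)cc1 | intermediate
22 | (E)-3-[4-(tert-butyldimethylsilyloxy)phenyl]acrylic acid | O=C(O)/C=C/c1ccc(O[Si](C)(C)C(C)(C)C)cc1 | intermediate
23 | 1β-ester of 19 with 22 | CC1(C)CC[C@@H](OC(=O)/C=C/c3ccc(O[Si](C)(C)C(C)(C)C)cc3)[C@]2(C)[C@@H](CO[Si](C)(C)C(C)(C)C)C(=C)CC[C@@H]12 | intermediate
24 | 8α,12-epoxide of 23 | CC1(C)CC[C@@H](OC(=O)/C=C/c3ccc(O[Si](C)(C)C(C)(C)C)cc3)[C@]2(C)[C@@H](CO[Si](C)(C)C(C)(C)C)[C@@]3(CO3)CC[C@@H]12 | intermediate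
25 | 7-ene with 12-OTMS and 11-OTBS | CC1(C)CC[C@@H](OC(=O)/C=C/c3ccc(O[Si](C)(C)C(C)(C)C)cc3)[C@]2(C)[C@@H](CO[Si](C)(C)C(C)(C)C)C(CO[Si](C)(C)C)=CC[C@@H]12 | intermediate
26 | 11,12-diol | CC1(C)CC[C@@H](OC(=O)/C=C/c3ccc(O[Si](C)(C)C(C)(C)C)cc3)[C@]2(C)[C@@H](CO)C(CO)=CC[C@@H]12 | intermediate
27 | O-TBS dialdehyde | CC1(C)CC[C@@H](OC(=O)/C=C/c3ccc(O[Si](C)(C)C(C)(C)C)cc3)[C@]2(C)[C@@H](C=O)C(C=O)=CC[C@@H]12 | intermediate
28 | 1β-[(E)-4-hydroxycinnamoyloxy]drim-7-ene-11,12-dial | CC1(C)CC[C@@H](OC(=O)/C=C/c2ccc(O)cc2)[C@]2(C)[C@@H](C=O)C(C=O)=CC[C@@H]12 | target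

Total step count: 20. Longest linear sequence: 17 steps (1–3, 6–14, 16–20).

Steps most likely to fail

Step 13. The seven-membered closure may be slow. Ionisation of the tertiary allylic silyl ether, hydration of the alkyne, or closure through the other rotamer about C1–C10 (which leads to the cis-decalin) could then compete.
The fallback uses known chemistry and sets out from 17. N-Iodosuccinimide in CH2Cl2/i-PrOH at −20 °C should trigger the halonium-induced semipinacol ring expansion: an iodonium ion forms on C9=C10 and C5 shifts anti to it. This gives 3-(but-3-yn-1-yl)-2-[2-(tert-butyldimethylsilyloxy)-1-iodoethyl]-2,4,4-trimethylcyclohexan-1-one F1, with the C2 methyl cis to the butynyl chain.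
Bu3SnH/AIBN in benzene at 80 °C under slow addition then closes ring B. The C9 radical cyclises 6-exo-dig onto the alkyne through a chair-like array with CH2OTBS equatorial, and the route comes back at 18.

Step 7. Site selectivity between the two trisubstituted alkenes of the diene may be poor, and the vinyl epoxide may open during handling.
The fallback sets out from 6 and postpones the second alkene. Sonogashira coupling with commercial tert-butyldimethyl(prop-2-yn-1-yloxy)silane (PdCl2(PPh3)2, CuI, Et3N) gives the cyclopentenyl enyne F2. In F2 only the ring alkene can be epoxidised, and DMDO gives the alkynyl epoxide F3 with oxygen anti to the allyl group.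
LiEt3BH opens F3 at C2 to the tertiary propargylic alcohol F4. Alkoxide-directed anti-carbomagnesiation (MeMgBr, CuI cat., THF, then H2O) puts the methyl group on C10 and hydrogen on C9 cis to C1. This is the required (E)-alkene, and the route comes back at 12.

Step 18. Proton loss may go toward C9, giving the tetrasubstituted 8-ene, or a hydride shift may give the saturated 12-aldehyde, instead of proton loss from C7.
The fallback sets out from 23 and avoids the epoxide. Ene-type allylic chlorination (NCS, PhSeCl cat., CH2Cl2) moves the alkene into the ring and gives the 12-chloro-7-ene F5. N-Methylmorpholine N-oxide in MeCN oxidises the allylic chloride to the 12-enal F6.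
CSA/MeOH then frees the C11 alcohol to give the 11-hydroxy-12-enal F7. Dess–Martin oxidation of that single alcohol brings the route back at 27.

Further compounds
F1 | step 13 | 3-(but-3-yn-1-yl)-2-[2-(tert-butyldimethylsilyloxy)-1-iodoethyl]-2,4,4-trimethylcyclohexan-1-one | CC1(C)CCC(=O)[C@](C)([C@H](CO[Si](C)(C)C(C)(C)C)I)[C@H]1CCC#C
F2 | step 7 | (S)-{[3-(5-allyl-4,4-dimethylcyclopent-1-en-1-yl)prop-2-yn-1-yl]oxy}(tert-butyl)dimethylsilane | C=CC[C@@H]1C(C#CCO[Si](C)(C)C(C)(C)C)=CCC1(C)C
F3 | step 7 | alkynyl epoxide, oxygen anti to allyl | C=CC[C@H]1C(C)(C)C[C@@H]2O[C@]12C#CCO[Si](C)(C)C(C)(C)C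
F4 | step 7 | (1S,2S)-2-allyl-1-[3-(tert-butyldimethylsilyloxy)prop-1-yn-1-yl]-3,3-dimethylcyclopentan-1-ol | C=CC[C@H]1C(C)(C)CC[C@@]1(O)C#CCO[Si](C)(C)C(C)(C)C
F5 | step 18 | 12-chloro-11-(tert-butyldimethylsilyloxy)drim-7-en-1β-yl (E)-3-[4-(tert-butyldimethylsilyloxy)phenyl]acrylate | CC1(C)CC[C@@H](OC(=O)/C=C/c3ccc(O[Si](C)(C)C(C)(C)C)cc3)[C@]2(C)[C@@H](CO[Si](C)(C)C(C)(C)C)C(CCl)=CC[C@@H]12
F6 | step 18 | 11-(tert-butyldimethylsilyloxy)-12-oxodrim-7-en-1β-yl (E)-3-[4-(tert-butyldimethylsilyloxy)phenyl]acrylate | CC1(C)CC[C@@H](OC(=O)/C=C/c3ccc(O[Si](C)(C)C(C)(C)C)cc3)[C@]2(C)[C@@H](CO[Si](C)(C)C(C)(C)C)C(C=O)=CC[C@@H]12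
F7 | step 18 | 11-hydroxy-12-oxodrim-7-en-1β-yl (E)-3-[4-(tert-butyldimethylsilyloxy)phenyl]acrylate | CC1(C)CC[C@@H](OC(=O)/C=C/c3ccc(O[Si](C)(C)C(C)(C)C)cc3)[C@]2(C)[C@@H](CO)C(C=O)=CC[C@@H]12
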